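**Retrosynthetic overview**
1. Numbering of the pinane part: C1 and C5 are the bridgeheads (C1 next to the spiro carbon C2), C6 is CMe2, C7 is the CH2 bridge, C10 is the CH2 between C2 and the isopropyl-bearing chromane carbon. The dihydropyran (O–C2 and C10–C) is cut last, by a Knoevenagel/hetero-Diels–Alder union of syncarpic acid, isobutyraldehyde and (+)-β-pinene 15.
2. 15 is built de novo from bicyclic keto ether 11: Wolff–Kishner removal of the C4 carbonyl, then Boord-type elimination to the C2=C10 double bond.
3. Key disconnection: C1–C2 and C5–C6 of 11 are cut together, which opens both carbocycles to the acyclic enol ether 9. Forward, this is a stepwise cationic [4+2] across the one-carbon tether C7: ketal-initiated Prins closure, then alkylation of the C6 cation by the silyl enol ether.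
4. Enabling feature: in the six-membered ring C1–C2–C3–C4–C5–C6, C2 is fully substituted and can be carried as an oxocarbenium ion. C6 is the gem-dimethyl carbon and becomes a tertiary cation when the C1=C6 alkene attacks C2. C4 (1,3 to C2, next to bridgehead C5) can carry a temporary enol ether that makes C5 nucleophilic. The C10 chloride, the diol ether on C2 and the C4 carbonyl are all removed again.
5. Ring order: cyclohexane C1–C2–C3–C4–C5–C7 and cyclobutane C1–C6–C5–C7 in step 5, dihydropyran in step 9. 9 comes from sulcatone, 2-chloro-1,1,1-trimethoxyethane and anti-pentane-2,4-diol.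

Key step: step 5

Assumption: the route is written for the enantiomer of the diol template that favours the (+)-β-pinene bridgehead series in step 5; the two enantiomers are equally available.

**Step 1**
Reactants: 1 2-chloro-1,1,1-trimethoxyethane; 2 anti-pentane-2,4-diol (enantiomer giving the (+)-β-pinene series in step 5)
Product: 3 2-(chloromethyl)-2-methoxy-trans-4,6-dimethyl-1,3-dioxane
Conditions: PPTS (cat.), toluene, 90 °C, MeOH distilled off
Reagents that add atoms: none
Why: Acid-catalysed orthoester exchange driven by removal of methanol; the C2-symmetric diol makes the new orthoester carbon non-stereogenic, so a single compound should result.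

**Step 2**
Reactants: 4 6-methylhept-5-en-2-one (sulcatone)
Product: 6 trimethyl[(6-methylhepta-1,5-dien-2-yl)oxy]silane, via lithium enolate 5 (not isolated)
Conditions: LDA, THF, −78 °C; TMSCl
Reagents that add atoms: chlorotrimethylsilane, C[Si](C)(C)Cl
Why: Kinetic deprotonation of a methyl ketone at the methyl group followed by O-silylation (silyl enol ether formation) fixes the nucleophilic carbon that becomes C3.

**Step 3**
Reactants: 6 trimethyl[(6-methylhepta-1,5-dien-2-yl)oxy]silane; 3 2-(chloromethyl)-2-methoxy-trans-4,6-dimethyl-1,3-dioxane
Product: 7 1-[2-(chloromethyl)-trans-4,6-dimethyl-1,3-dioxan-2-yl]-6-methylhept-5-en-2-one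
Conditions: TMSOTf (5 mol%), CH2Cl2, −78 °C; Et3N quench
Reagents that add atoms: none
Why: Mukaiyama-type alkylation in which the Lewis acid ionises the exocyclic methoxy group to a dioxan-2-ylium ion that is attacked by the silyl enol ether (far more nucleophilic than the trisubstituted alkene), giving the β-keto ketal without a new stereocentre.

**Step 4**
Reactants: 7 1-[2-(chloromethyl)-trans-4,6-dimethyl-1,3-dioxan-2-yl]-6-methylhept-5-en-2-one
Product: 9 tert-butyl({(2E)-1-[2-(chloromethyl)-trans-4,6-dimethyl-1,3-dioxan-2-yl]-6-methylhepta-2,5-dien-2-yl}oxy)dimethylsilane, via lithium E-enolate 8 (not isolated)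
Conditions: LiTMP, LiBr, THF, −78 °C; TBSCl, HMPA, −78 → 0 °C
Reagents that add atoms: tert-butylchlorodimethylsilane, CC(C)(C)[Si](C)(C)Cl
Why: Kinetic enolisation by the hindered lithium amide should go to the unbranched C5 methylene and not to the neopentyl-type C3 methylene between ketal and carbonyl, and the closed deprotonation transition state of LiTMP/LiBr should give the E(O)-enolate, which is trapped on oxygen (silyl enol ether formation) so that C3 and C7 are cis on the C4=C5 double bond.

**Step 5**
Reactants: 9 tert-butyl({(2E)-1-[2-(chloromethyl)-trans-4,6-dimethyl-1,3-dioxan-2-yl]-6-methylhepta-2,5-dien-2-yl}oxy)dimethylsilane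
Product: 11 4-(chloromethyl)-4-[(anti-4-hydroxypentan-2-yl)oxy]-6,6-dimethylbicyclo[3.1.1]heptan-2-one (bridgeheads as in (+)-β-pinene; CH2Cl anti to the CMe2 bridge), via monocyclic tertiary cation 10 (not isolated)
Conditions: TiCl4 (1.1 equiv), CH2Cl2 (0.005 M), −78 °C; aq. NaHCO3
Reagents that add atoms: none
Why: Proposed new method: TiCl4 should open the dioxane ketal to an oxocarbenium ion at C2, which the trisubstituted alkene attacks through C1 in a chair-like Prins closure (ring C1–C2–C3–C4–C5–C7, exo with respect to both π bonds) to give tertiary cation 10 at C6; with C6 axial this cation lies 1,3 over the E-silyl enol ether, whose C5 carbon closes the cyclobutane C1–C6–C5–C7 (enol-exo four-membered closure onto a carbocation) before TBSCl is lost to leave the C4 ketone. The closest known reaction types are the ketal-initiated cation–olefin cyclization on a chiral diol template, the silyl-enol-ether-terminated polyene cyclization, the Lewis-acid SN1 tert-alkylation of silyl enol ethers and the stepwise cationic [2+2] cycloaddition in which an enol ether closes a cyclobutane onto a tertiary cation; what has not been shown is such a terminating alkylation forming a four-membered ring across a cyclohexene, the oxygen-directed Markovnikov counterpart of the terpinyl-to-pinyl cation closure. It should be feasible because the silyl enol ether is a far better nucleophile than the ring alkene of a terpinyl cation and the closure ends in a silyloxocarbenium ion instead of a strained tertiary cation, which pays for the ring strain. C2 is set by the diol template (attack anti to the C–O bond that TiCl4 cleaves), C1 by the chair with the alkene substituent C6 and the CH2Cl group equatorial, and C5 has no choice because the two one-carbon bridges must leave C1 and C5 on the same face. The step needs the Prins closure to precede any reaction of the enol ether and C–C closure to beat proton loss or heteroatom capture: direct attack of the enol ether on C2 would have to form a four-membered ring, the oxygen on C4 polarises the enol ether so that only C5 can bond to C6, the E geometry puts C3 and C7 cis as the first ring requires, and the only oxygen near C6 (the ether on C2) could at most form an oxetane. Diastereomers of the other bridgehead series, if formed, are removed by chromatography here, and either C2 epimer of the wanted series is usable because C2 is flattened in step 8.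

**Step 6**
Reactants: 11 4-(chloromethyl)-4-[(anti-4-hydroxypentan-2-yl)oxy]-6,6-dimethylbicyclo[3.1.1]heptan-2-one
Product: 12 hydrazone of 11
Conditions: N2H4·H2O, EtOH, AcOH (cat.), 60 °C
Reagents that add atoms: hydrazine, NN
Why: Hydrazone formation at the only carbonyl group; the neopentyl-type chloride and the tertiary ether should not react and no stereocentre is touched.

**Step 7**
Reactants: 12 hydrazone of 11
Product: 13 2-(chloromethyl)-2-[(anti-4-hydroxypentan-2-yl)oxy]-6,6-dimethylbicyclo[3.1.1]heptane (configuration as in 11)
Conditions: KOtBu, DMSO, 25 °C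
Reagents that add atoms: none
Why: Wolff–Kishner reduction of the preformed hydrazone at room temperature goes through N–H deprotonation, loss of N2 and protonation of a C4 carbanion, which (unlike a C4 radical) should not open the adjacent cyclobutane, and the mild conditions should avoid β-elimination of the C2 ether.

**Step 8**
Reactants: 13 2-(chloromethyl)-2-[(anti-4-hydroxypentan-2-yl)oxy]-6,6-dimethylbicyclo[3.1.1]heptane
Product: 15 (+)-β-pinene, (1R,5R)-6,6-dimethyl-2-methylidenebicyclo[3.1.1]heptane, via organolithium 14 (not isolated)
Conditions: n-BuLi (1 equiv), THF, −78 °C; LiDBB (2.2 equiv), −78 °C; H2O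
Reagents that add atoms: none
Why: Boord-type reductive β-elimination in which electron transfer turns the primary C–Cl bond into a C–Li bond that at once expels the β-alkoxide (the diol auxiliary), creating the exocyclic C2=C10 double bond while C1 and C5 stay untouched and the C2 centre is deliberately erased.

**Step 9**
Reactants: 15 (+)-β-pinene; 16 syncarpic acid (2,2,4,4-tetramethylcyclohexane-1,3,5-trione); 17 2-methylpropanal
Product: 19 CNP0534730.2, 4-isopropyl-6,6,6′,6′,8,8-hexamethyl-3,4-dihydrospiro[chromene-2,2′-bicyclo[3.1.1]heptane]-5,7(6H,8H)-dione (configuration as in the SMILES), via o-quinone methide 18 (not isolated)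
Conditions: ethylenediammonium diacetate (cat.), toluene, 100 °C, sealed tube
Reagents that add atoms: none
Why: Domino Knoevenagel condensation/inverse-electron-demand hetero-Diels–Alder reaction in which the quinone methide oxygen bonds to the more substituted alkene carbon C2 from the face opposite the CMe2 bridge (setting the spiro centre), while the endo/exo orientation that sets the isopropyl-bearing carbon is only weakly biased, so the target should have to be separated by chromatography from its epimer at that carbon.

**Compound list**
1 | 2-chloro-1,1,1-trimethoxyethane | COC(CCl)(OC)OC | starting material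
2 | anti-pentane-2,4-diol (one enantiomer; hand of the diol not drawn here or in 3, 7–14 and F8) | CC(O)CC(C)O | starting material
3 | 2-(chloromethyl)-2-methoxy-trans-4,6-dimethyl-1,3-dioxane | COC1(CCl)OC(C)CC(C)O1 | intermediate
4 | 6-methylhept-5-en-2-one (sulcatone) | CC(=O)CCC=C(C)C | starting material
5 | lithium 6-methylhepta-1,5-dien-2-olate | [Li]OC(=C)CCC=C(C)C | intermediate (not isolated)
6 | trimethyl[(6-methylhepta-1,5-dien-2-yl)oxy]silane | C=C(O[Si](C)(C)C)CCC=C(C)C | intermediate
7 | 1-[2-(chloromethyl)-trans-4,6-dimethyl-1,3-dioxan-2-yl]-6-methylhept-5-en-2-one | CC(C)=CCCC(=O)CC1(CCl)OC(C)CC(C)O1 | intermediate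
8 | lithium E-enolate of 7 | CC(C)=CC/C=C(/O[Li])CC1(CCl)OC(C)CC(C)O1 | intermediate (not isolated)
9 | tert-butyl({(2E)-1-[2-(chloromethyl)-trans-4,6-dimethyl-1,3-dioxan-2-yl]-6-methylhepta-2,5-dien-2-yl}oxy)dimethylsilane | CC(C)=CC/C=C(/O[Si](C)(C)C(C)(C)C)CC1(CCl)OC(C)CC(C)O1 | intermediate
10 | monocyclic tertiary cation (trichlorotitanium alkoxide) | C[C+](C)[C@@H]1CC=C(O[Si](C)(C)C(C)(C)C)C[C@]1(CCl)OC(C)CC(C)O[Ti](Cl)(Cl)Cl | intermediate (not isolated)
11 | 4-(chloromethyl)-4-[(anti-4-hydroxypentan-2-yl)oxy]-6,6-dimethylbicyclo[3.1.1]heptan-2-one | ClC[C@]1(OC(C)CC(C)O)CC(=O)[C@@H]2C[C@H]1C2(C)C | intermediate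
12 | hydrazone of 11 | ClC[C@]1(OC(C)CC(C)O)CC(=NN)[C@@H]2C[C@H]1C2(C)C | intermediate
13 | 2-(chloromethyl)-2-[(anti-4-hydroxypentan-2-yl)oxy]-6,6-dimethylbicyclo[3.1.1]heptane | ClC[C@]1(OC(C)CC(C)O)CC[C@@H]2C[C@H]1C2(C)C | intermediate
14 | β-alkoxy organolithium from 13 | [Li]C[C@]1(OC(C)CC(C)O[Li])CC[C@@H]2C[C@H]1C2(C)C | intermediate (not isolated)
15 | (+)-β-pinene | C=C1CC[C@@H]2C[C@H]1C2(C)C | intermediate
16 | syncarpic acid | CC1(C)C(=O)CC(=O)C(C)(C)C1=O | starting material
17 | 2-methylpropanal | CC(C)C=O | starting material
18 | 2,2,4,4-tetramethyl-6-(2-methylpropylidene)cyclohexane-1,3,5-trione | CC(C)C=C1C(=O)C(C)(C)C(=O)C(C)(C)C1=O | intermediate (not isolated)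
19 | CNP0534730.2 | CC(C)[C@H]1C[C@]2(CC[C@@H]3C[C@H]2C3(C)C)OC2=C1C(=O)C(C)(C)C(=O)C2(C)C | target

**Totals**
Total steps: 9. Longest linear sequence: 8 steps (from 4 through steps 2–9, or from 1 through steps 1 and 3–9).

**Steps most likely to fail**

Step 5 (proposed new method). The tertiary cation may be lost to proton elimination or chloride capture before the four-membered ring closes, the enol ether may react early with the oxocarbenium ion, or the diol template may discriminate the two bridgehead series poorly.
The fallback uses known chemistry, sets out from 4 and returns at 15. Horner–Wadsworth–Emmons reaction of 4 with diethylphosphonoacetic acid (NaH, THF) should give geranic acid F1. Oxalyl chloride converts it into geranoyl chloride F2. With Et3N in refluxing toluene at high dilution, F2 loses HCl to the cross-conjugated vinylketene F3, which closes by the known intramolecular ketene–alkene [2+2] cycloaddition to racemic 7,7-dimethyl-2-methylidenebicyclo[3.1.1]heptan-6-one F4. Ketalisation with (2R,4R)-pentane-2,4-diol F11 gives two diastereomeric ketals. The one with the bridgeheads of 15, ketal F5, is separated and hydrolysed to the enantiopure ketone F6. Its hydrazone F7 is reduced under Wolff–Kishner conditions (KOH, diethylene glycol, heat) to 15.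

Step 4. Regio- or geometric control in the enolisation may be lost (deprotonation on the ketal side, or formation of the Z-enolate, which cannot enter the first ring closure).
The fallback sets out from 3 and returns at 9. TMSOTf-catalysed alkylation of commercial 2-(trimethylsilyloxy)buta-1,3-diene by 3 at its terminal carbon should give the vinyl ketone 1-[2-(chloromethyl)-trans-4,6-dimethyl-1,3-dioxan-2-yl]but-3-en-2-one F8. Conjugate addition of (2-methylprop-1-en-1-yl)magnesium bromide, catalysed by CuBr·SMe2 in the presence of TBSCl and HMPA, then forms the C5=C4 enolate regiospecifically and traps it as 9. Addition through the s-trans enone should place the silyloxy group trans to the new allylic substituent.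

Step 9. Endo/exo discrimination in the cycloaddition may be poor, so that the epimer at the isopropyl-bearing carbon is formed alongside or in preference to 19.
The fallback sets out from 19 as obtained together with its epimer at the isopropyl-bearing carbon F9, and returns at 19. DDQ dehydrogenation of the mixture at the allylic C–H next to the enol ether should converge both epimers on the single 2H-chromene F10. Hydrogenation (H2, Pd/C, EtOAc) should then add hydrogen to the chromene C3=C4 double bond from the face turned away from bridgehead C1 and the CMe2 bridge. That places the isopropyl group cis to C1, as in 19.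

**Further compounds**
F1 | step 5 | geranic acid, (2E)-3,7-dimethylocta-2,6-dienoic acid | CC(C)=CCC/C(C)=C/C(=O)O
F2 | step 5 | geranoyl chloride | CC(C)=CCC/C(C)=C/C(Cl)=O
F3 | step 5 | 7-methyl-3-methylideneocta-1,6-dien-1-one (vinylketene, not isolated) | O=C=CC(=C)CCC=C(C)C
F4 | step 5 | racemic 7,7-dimethyl-2-methylidenebicyclo[3.1.1]heptan-6-one | C=C1CCC2C(=O)C1C2(C)C
F5 | step 5 | (4R,6R)-4,6-dimethyl-1,3-dioxane ketal of the enantiomer of F4 with the bridgeheads of 15 | C=C1CC[C@@H]2C3(O[C@H](C)C[C@@H](C)O3)[C@H]1C2(C)C
F6 | step 5 | 7,7-dimethyl-2-methylidenebicyclo[3.1.1]heptan-6-one, enantiomer with the bridgeheads of 15 | C=C1CC[C@@H]2C(=O)[C@H]1C2(C)C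
F7 | step 5 | hydrazone of F6 | C=C1CC[C@@H]2C(=NN)[C@H]1C2(C)C
F8 | step 4 | 1-[2-(chloromethyl)-trans-4,6-dimethyl-1,3-dioxan-2-yl]but-3-en-2-one | C=CC(=O)CC1(CCl)OC(C)CC(C)O1
F9 | step 9 | epimer of 19 at the isopropyl-bearing carbon | CC(C)[C@@H]1C[C@]2(CC[C@@H]3C[C@H]2C3(C)C)OC2=C1C(=O)C(C)(C)C(=O)C2(C)C
F10 | step 9 | 2H-chromene (3,4-didehydro derivative of 19) | CC(C)C1=C[C@]2(CC[C@@H]3C[C@H]2C3(C)C)OC2=C1C(=O)C(C)(C)C(=O)C2(C)C
F11 | step 5 | (2R,4R)-pentane-2,4-diol | C[C@@H](O)C[C@@H](C)O
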